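Ring B (C3a, C4, C5, C6, C7, C7a) is cut at C4–C5. The feature used is that C4 is a neopentyl CH2 on quaternary C3a and C5 is the only enolisable carbon next to the C6 ketone, itself part of the vinylogous ester O1–C7a=C7–C6=O attached to ring A. One base-mediated aldol condensation of a C4 aldehyde therefore closes ring B as the 5-methoxy cross-conjugated dienone, which C3a keeps from aromatising. The precursor is the (E)-2-(3-methoxy-2-oxopropylidene)tetrahydrofuran-3-carbaldehyde; its crowded E alkene (C6 cis to C3a) is set beforehand by a temporary δ-lactone through the C4 oxygen. Conjugate reduction then gives the target.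

Key step: step 10

Remark: in the Why lines the atoms carry the benzofuran numbers of the target (O1, C2, C3, C3a, C4 to C7, C7a) in every intermediate.
Assumption: (R)-TRIP is taken to deliver the (1R,2R) alcohol in step 1, as with other aryl aldehydes; if the sense is opposite for this aldehyde, (S)-TRIP is used.

Step 1
Reactants: 1 3,4,5-trimethoxybenzaldehyde; 2 (E)-crotylboronic acid pinacol ester
Product: 4 (1R,2R)-2-methyl-1-(3,4,5-trimethoxyphenyl)but-3-en-1-ol, via pinacol borate ester 3 (not isolated)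
Conditions: (R)-TRIP (5 mol %), 4 Å MS, PhMe, −30 °C; then H2O
Reagents that add atoms: none
Why: Chiral phosphoric acid catalysed crotylboration through a closed chair transition state, in which the E boronate sets the 1,2-anti relationship and the catalyst selects the aldehyde face, so that C2 and C3 are both set as R.

Step 2
Reactants: 4 (1R,2R)-2-methyl-1-(3,4,5-trimethoxyphenyl)but-3-en-1-ol
Product: 6 (1R,2R)-2-methyl-1-(3,4,5-trimethoxyphenyl)butane-1,4-diol, via B-alkyl-9-BBN adduct 5 (not isolated)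
Conditions: 9-BBN (2.5 equiv), THF, 0 → 23 °C; then NaOH, H2O2, H2O, 0 °C
Reagents that add atoms: hydrogen peroxide, OO
Why: Anti-Markovnikov hydroboration of the terminal alkene followed by oxidation of the C–B bond, which touches neither stereocentre.

Step 3
Reactants: 6 (1R,2R)-2-methyl-1-(3,4,5-trimethoxyphenyl)butane-1,4-diol
Product: 8 (4R,5R)-4-methyl-5-(3,4,5-trimethoxyphenyl)dihydrofuran-2(3H)-one, via lactol 7 (not isolated)
Conditions: TEMPO (10 mol %), PhI(OAc)2 (2.5 equiv), CH2Cl2, 23 °C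
Reagents that add atoms: none
Why: Oxidative lactonisation of a 1,4-diol, in which the oxoammonium salt oxidises the primary alcohol in preference to the benzylic one, the hydroxy aldehyde closes to the lactol and this is oxidised on to the γ-lactone.

Step 4
Reactants: 8 (4R,5R)-4-methyl-5-(3,4,5-trimethoxyphenyl)dihydrofuran-2(3H)-one; 9 allyl bromide
Product: 10 (3R,4R,5R)-3-allyl-4-methyl-5-(3,4,5-trimethoxyphenyl)dihydrofuran-2(3H)-one
Conditions: LiN(iPr)2, THF, −78 °C; then allyl bromide, −78 → −30 °C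
Reagents that add atoms: none
Why: Alkylation of the lactone enolate, expected trans to the C3 methyl group, although the configuration of this carbon is erased again when it is re-enolised in step 5.

Step 5
Reactants: 10 (3R,4R,5R)-3-allyl-4-methyl-5-(3,4,5-trimethoxyphenyl)dihydrofuran-2(3H)-one; 11 formaldehyde
Product: 12 (3S,4R,5R)-3-allyl-3-(hydroxymethyl)-4-methyl-5-(3,4,5-trimethoxyphenyl)dihydrofuran-2(3H)-one
Conditions: LiN(iPr)2, THF, −78 °C; then CH2O (g), −78 → −40 °C; then H2O
Reagents that add atoms: none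
Why: Aldol addition of the tetrasubstituted lactone enolate to formaldehyde on the face anti to the adjacent C3 methyl group (the usual 3,4-trans preference of butyrolactone enolates), which sets quaternary C3a with the allyl group cis to methyl and C4 trans to it.

Step 6
Reactants: 12 (3S,4R,5R)-3-allyl-3-(hydroxymethyl)-4-methyl-5-(3,4,5-trimethoxyphenyl)dihydrofuran-2(3H)-one; 13 acetic anhydride
Product: 14 [(3S,4R,5R)-3-allyl-4-methyl-2-oxo-5-(3,4,5-trimethoxyphenyl)tetrahydrofuran-3-yl]methyl acetate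
Conditions: Ac2O, pyridine, DMAP (cat.), CH2Cl2, 23 °C
Reagents that add atoms: none
Why: DMAP-catalysed acetylation of the neopentyl primary alcohol, which tethers the future C6 and C7 to the C4 oxygen.

Step 7
Reactants: 14 [(3S,4R,5R)-3-allyl-4-methyl-2-oxo-5-(3,4,5-trimethoxyphenyl)tetrahydrofuran-3-yl]methyl acetate
Product: 16 (2R,3R,3aS)-3a-allyl-3-methyl-2-(3,4,5-trimethoxyphenyl)-2,3,3a,4-tetrahydro-6H-furo[3,2-c]pyran-6-one, via β-keto δ-lactone 15 (not isolated)
Conditions: LiN(SiMe3)2 (2.5 equiv), THF, −78 → 0 °C; then AcOH; then PPTS (cat.), 4 Å MS, PhMe, 60 °C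
Reagents that add atoms: none
Why: Dieckmann-type Claisen condensation of a β-acetoxy ester (6-exo-trig attack of the acetate enolate on the lactone carbonyl C7a, driven by the β-dicarbonyl enolate) followed by mildly acidic condensation of the released benzylic hydroxyl with the C7a carbonyl to the cyclic enol ether, which breaks no bond to a stereocentre and locks C6 cis to C3a inside the new lactone ring.

Step 8
Reactants: 16 (2R,3R,3aS)-3a-allyl-3-methyl-2-(3,4,5-trimethoxyphenyl)-2,3,3a,4-tetrahydro-6H-furo[3,2-c]pyran-6-one; 17 tributyl(methoxymethyl)stannane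
Product: 19 (E)-1-[(3S,4R,5R)-3-allyl-3-(hydroxymethyl)-4-methyl-5-(3,4,5-trimethoxyphenyl)dihydrofuran-2(3H)-ylidene]-3-methoxypropan-2-one, via cyclic hemiketal 18 (not isolated)
Conditions: Bu3SnCH2OMe, n-BuLi, THF, −78 °C; then 16, −78 °C; then H2O (pH 7)
Reagents that add atoms: none
Why: 1,2-Addition of an α-alkoxy organolithium (from tin–lithium exchange) to the lactone carbonyl should stop at the lithium hemiketal at −78 °C, and after a cold quench the hemiketal opens to the δ-hydroxy vinylogous ester with the E geometry inherited from the ring.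

Step 9
Reactants: 19 (E)-1-[(3S,4R,5R)-3-allyl-3-(hydroxymethyl)-4-methyl-5-(3,4,5-trimethoxyphenyl)dihydrofuran-2(3H)-ylidene]-3-methoxypropan-2-one
Product: 20 (2E,3R,4R,5R)-3-allyl-2-(3-methoxy-2-oxopropylidene)-4-methyl-5-(3,4,5-trimethoxyphenyl)tetrahydrofuran-3-carbaldehyde
Conditions: Dess–Martin periodinane, pyridine, CH2Cl2, 0 → 23 °C
Reagents that add atoms: none
Why: Oxidation of the neopentyl primary alcohol with a hypervalent iodine reagent under pyridine buffering, conditions with neither strong acid nor a nucleophile that could isomerise the push–pull alkene, to an aldehyde that has no α-hydrogen.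

Step 10
Reactants: 20 (2E,3R,4R,5R)-3-allyl-2-(3-methoxy-2-oxopropylidene)-4-methyl-5-(3,4,5-trimethoxyphenyl)tetrahydrofuran-3-carbaldehyde
Product: 22 (2R,3R,3aS)-3a-allyl-5-methoxy-3-methyl-2-(3,4,5-trimethoxyphenyl)-3,3a-dihydro-1-benzofuran-6(2H)-one, via aldol adduct 21 (not isolated)
Conditions: KOtBu (1.1 equiv), THF/t-BuOH (5:1), −20 → 23 °C
Reagents that add atoms: none
Why: KOtBu removes a C5 proton (the only enolisable position, since the aldehyde sits on quaternary C3a and C7–H is vinylic), the s-trans enolate adds to the C4 formyl group to give aldolate 21, and E1cB loss of hydroxide forms C4=C5. The closest known reaction is the base-mediated aldol condensation of 5-oxo aldehydes with a quaternary α-carbon to 4,4-disubstituted cyclohexenones. Ring B closes in the 6-(enolendo)-exo-trig mode. No stereocentre is created: the C4 and C5 centres of 21 are erased on dehydration, and C2, C3 and C3a cannot be enolised. The step needs C6 cis to C3a, which is secured by the E geometry built into 20 through lactone 16 and by a non-nucleophilic base that should neither add to C7a and isomerise the alkene nor attack the aldehyde, while quaternary C3a blocks aromatisation of the dienone. The temperature is held at or below 23 °C so that the allyl group does not leave C3a by a [3,3] shift.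

Step 11
Reactants: 22 (2R,3R,3aS)-3a-allyl-5-methoxy-3-methyl-2-(3,4,5-trimethoxyphenyl)-3,3a-dihydro-1-benzofuran-6(2H)-one
Product: 24 (2R,3R,3aR,5R)-3a-allyl-5-methoxy-3-methyl-2-(3,4,5-trimethoxyphenyl)-3,3a,4,5-tetrahydro-1-benzofuran-6(2H)-one, via C5 epimer 23 (not isolated)
Conditions: [(Ph3P)CuH]6 (0.5 equiv), H2O, PhH/THF, 23 °C; then DBU (0.2 equiv), CH2Cl2, 23 °C
Reagents that add atoms: none
Why: Copper hydride conjugate reduction should deliver hydride to C4 of the C4=C5 enone arm only (the C7=C7a arm is a β-alkoxy, β,β-disubstituted vinylogous ester and the allyl group is an isolated alkene), and base equilibration of the α-methoxy ketone then places the C5 methoxy group equatorial, trans to the axial C3a allyl group, which is the 5R configuration.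

Compound list
1 | 3,4,5-trimethoxybenzaldehyde | COc1cc(C=O)cc(OC)c1OC | starting material
2 | (E)-crotylboronic acid pinacol ester | C/C=C/CB1OC(C)(C)C(C)(C)O1 | starting material
3 | 4,4,5,5-tetramethyl-2-{[(1R,2R)-2-methyl-1-(3,4,5-trimethoxyphenyl)but-3-en-1-yl]oxy}-1,3,2-dioxaborolane | CC1(C)OB(O[C@@H](c2cc(OC)c(OC)c(OC)c2)[C@@H](C=C)C)OC1(C)C | intermediate
4 | (1R,2R)-2-methyl-1-(3,4,5-trimethoxyphenyl)but-3-en-1-ol | O[C@@H](c1cc(OC)c(OC)c(OC)c1)[C@@H](C=C)C | intermediate
5 | 9-[(3R,4R)-4-hydroxy-3-methyl-4-(3,4,5-trimethoxyphenyl)butyl]-9-borabicyclo[3.3.1]nonane | O[C@@H](c1cc(OC)c(OC)c(OC)c1)[C@@H](CCB1C2CCCC1CCC2)C | intermediate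
6 | (1R,2R)-2-methyl-1-(3,4,5-trimethoxyphenyl)butane-1,4-diol | O[C@@H](c1cc(OC)c(OC)c(OC)c1)[C@@H](CCO)C | intermediate
7 | (4R,5R)-4-methyl-5-(3,4,5-trimethoxyphenyl)tetrahydrofuran-2-ol (both anomers) | OC1C[C@@H](C)[C@H](c2cc(OC)c(OC)c(OC)c2)O1 | intermediate
8 | (4R,5R)-4-methyl-5-(3,4,5-trimethoxyphenyl)dihydrofuran-2(3H)-one | O=C1C[C@@H](C)[C@H](c2cc(OC)c(OC)c(OC)c2)O1 | intermediate
9 | allyl bromide | C=CCBr | starting material
10 | (3R,4R,5R)-3-allyl-4-methyl-5-(3,4,5-trimethoxyphenyl)dihydrofuran-2(3H)-one | C=CC[C@H]1C(=O)O[C@@H](c2cc(OC)c(OC)c(OC)c2)[C@@H]1C | intermediate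
11 | formaldehyde (gas from cracked paraformaldehyde) | C=O | starting material
12 | (3S,4R,5R)-3-allyl-3-(hydroxymethyl)-4-methyl-5-(3,4,5-trimethoxyphenyl)dihydrofuran-2(3H)-one | C=CC[C@]1(CO)C(=O)O[C@@H](c2cc(OC)c(OC)c(OC)c2)[C@@H]1C | intermediate
13 | acetic anhydride | CC(=O)OC(C)=O | starting material
14 | [(3S,4R,5R)-3-allyl-4-methyl-2-oxo-5-(3,4,5-trimethoxyphenyl)tetrahydrofuran-3-yl]methyl acetate | C=CC[C@]1(COC(C)=O)C(=O)O[C@@H](c2cc(OC)c(OC)c(OC)c2)[C@@H]1C | intermediate
15 | (5S)-5-allyl-4-hydroxy-5-[(1R,2R)-1-hydroxy-1-(3,4,5-trimethoxyphenyl)propan-2-yl]-5,6-dihydro-2H-pyran-2-one | C=CC[C@]1([C@@H](C)[C@@H](O)c2cc(OC)c(OC)c(OC)c2)COC(=O)C=C1O | intermediate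
16 | (2R,3R,3aS)-3a-allyl-3-methyl-2-(3,4,5-trimethoxyphenyl)-2,3,3a,4-tetrahydro-6H-furo[3,2-c]pyran-6-one | C=CC[C@]12COC(=O)C=C1O[C@@H](c1cc(OC)c(OC)c(OC)c1)[C@@H]2C | intermediate
17 | tributyl(methoxymethyl)stannane | CCCC[Sn](CCCC)(CCCC)COC | starting material
18 | (2R,3R,3aS)-3a-allyl-6-(methoxymethyl)-3-methyl-2-(3,4,5-trimethoxyphenyl)-2,3,3a,4-tetrahydro-6H-furo[3,2-c]pyran-6-ol (both C6 epimers) | C=CC[C@]12COC(O)(COC)C=C1O[C@@H](c1cc(OC)c(OC)c(OC)c1)[C@@H]2C | intermediate
19 | (E)-1-[(3S,4R,5R)-3-allyl-3-(hydroxymethyl)-4-methyl-5-(3,4,5-trimethoxyphenyl)dihydrofuran-2(3H)-ylidene]-3-methoxypropan-2-one | C=CC[C@]1(CO)/C(=C\C(=O)COC)O[C@@H](c2cc(OC)c(OC)c(OC)c2)[C@@H]1C | intermediate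
20 | (2E,3R,4R,5R)-3-allyl-2-(3-methoxy-2-oxopropylidene)-4-methyl-5-(3,4,5-trimethoxyphenyl)tetrahydrofuran-3-carbaldehyde | C=CC[C@]1(C=O)/C(=C\C(=O)COC)O[C@@H](c2cc(OC)c(OC)c(OC)c2)[C@@H]1C | intermediate
21 | (2R,3R,3aS)-3a-allyl-4-hydroxy-5-methoxy-3-methyl-2-(3,4,5-trimethoxyphenyl)-3,3a,4,5-tetrahydro-1-benzofuran-6(2H)-one (C4 and C5 epimers) | C=CC[C@]12C(O)C(OC)C(=O)C=C1O[C@@H](c1cc(OC)c(OC)c(OC)c1)[C@@H]2C | intermediate
22 | (2R,3R,3aS)-3a-allyl-5-methoxy-3-methyl-2-(3,4,5-trimethoxyphenyl)-3,3a-dihydro-1-benzofuran-6(2H)-one | C=CC[C@]12C=C(OC)C(=O)C=C1O[C@@H](c1cc(OC)c(OC)c(OC)c1)[C@@H]2C | intermediate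
23 | (2R,3R,3aR,5S)-3a-allyl-5-methoxy-3-methyl-2-(3,4,5-trimethoxyphenyl)-3,3a,4,5-tetrahydro-1-benzofuran-6(2H)-one | C=CC[C@]12C[C@H](OC)C(=O)C=C1O[C@@H](c1cc(OC)c(OC)c(OC)c1)[C@@H]2C | intermediate
24 | (2R,3R,3aR,5R)-3a-allyl-5-methoxy-3-methyl-2-(3,4,5-trimethoxyphenyl)-3,3a,4,5-tetrahydro-1-benzofuran-6(2H)-one | C=CC[C@]12C[C@@H](OC)C(=O)C=C1O[C@@H](c1cc(OC)c(OC)c(OC)c1)[C@@H]2C | target

Total step count: 11. Longest linear sequence: 11 steps (1 to 24); all other starting materials enter as purchased reagents.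

Steps most likely to fail

Step 7. The acetate enolate may fragment to ketene and the alkoxide of 12 before it adds to the hindered C7a carbonyl, and the acid-promoted ring closure may stall at the hemiketal stage. The fallback sets out from 12 and forms the C7–C7a bond intermolecularly. An excess of the lithium enolate of tert-butyl acetate (LiN(iPr)2, THF, −78 °C) is added to the lactone carbonyl to give tert-butyl 2-[(3S,4R,5R)-3-allyl-2-hydroxy-3-(hydroxymethyl)-4-methyl-5-(3,4,5-trimethoxyphenyl)tetrahydrofuran-2-yl]acetate F1. TFA in CH2Cl2 at 0 °C should then dehydrate the hemiketal, remove the tert-butyl group and let the acid lactonise onto the primary hydroxyl, the acid-mobile alkene being drained through its E form. The sequence comes back to the route at 16.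

Step 8. The lithium hemiketal may open in the flask so that a second equivalent of the organolithium adds to the released ketone, or the alkene geometry may drift while the hemiketal is handled. The fallback sets out from 16. i-PrMgCl and MeNHOMe·HCl in THF at −20 °C open the lactone to (E)-2-[(3S,4R,5R)-3-allyl-3-(hydroxymethyl)-4-methyl-5-(3,4,5-trimethoxyphenyl)dihydrofuran-2(3H)-ylidene]-N-methoxy-N-methylacetamide F2. TESCl and imidazole give its triethylsilyl ether F3. MeOCH2Li (from Bu3SnCH2OMe and n-BuLi) should then stop at the chelated adduct and give the silyl-protected ketone F4 on work-up. HF·pyridine removes the silyl group, and the route is rejoined at 19.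

Step 10. Hydroxide formed during the condensation may attack the formyl group and cleave it from C3a in a retro-Claisen manner, or the reaction may stall at the aldol stage because hydroxide leaves slowly. The fallback sets out from 20 and separates addition from elimination. LiN(SiMe3)2 in THF at −78 °C with a cold quench should give aldol 21, which is now isolated. MsCl and Et3N convert it into (2R,3R,3aS)-3a-allyl-5-methoxy-3-methyl-6-oxo-2-(3,4,5-trimethoxyphenyl)-2,3,3a,4,5,6-hexahydro-1-benzofuran-4-yl methanesulfonate F5, and DBU in CH2Cl2 at 0 °C eliminates the sulfonate. The route is rejoined at 22.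

Further compounds
F1 | step 7 | tert-butyl 2-[(3S,4R,5R)-3-allyl-2-hydroxy-3-(hydroxymethyl)-4-methyl-5-(3,4,5-trimethoxyphenyl)tetrahydrofuran-2-yl]acetate | C=CC[C@]1(CO)C(O)(CC(=O)OC(C)(C)C)O[C@@H](c2cc(OC)c(OC)c(OC)c2)[C@@H]1C
F2 | step 8 | (E)-2-[(3S,4R,5R)-3-allyl-3-(hydroxymethyl)-4-methyl-5-(3,4,5-trimethoxyphenyl)dihydrofuran-2(3H)-ylidene]-N-methoxy-N-methylacetamide | C=CC[C@]1(CO)/C(=C\C(=O)N(C)OC)O[C@@H](c2cc(OC)c(OC)c(OC)c2)[C@@H]1C
F3 | step 8 | (E)-2-[(3S,4R,5R)-3-allyl-4-methyl-3-{[(triethylsilyl)oxy]methyl}-5-(3,4,5-trimethoxyphenyl)dihydrofuran-2(3H)-ylidene]-N-methoxy-N-methylacetamide | C=CC[C@]1(CO[Si](CC)(CC)CC)/C(=C\C(=O)N(C)OC)O[C@@H](c2cc(OC)c(OC)c(OC)c2)[C@@H]1C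
F4 | step 8 | (E)-1-[(3S,4R,5R)-3-allyl-4-methyl-3-{[(triethylsilyl)oxy]methyl}-5-(3,4,5-trimethoxyphenyl)dihydrofuran-2(3H)-ylidene]-3-methoxypropan-2-one | C=CC[C@]1(CO[Si](CC)(CC)CC)/C(=C\C(=O)COC)O[C@@H](c2cc(OC)c(OC)c(OC)c2)[C@@H]1C
F5 | step 10 | (2R,3R,3aS)-3a-allyl-5-methoxy-3-methyl-6-oxo-2-(3,4,5-trimethoxyphenyl)-2,3,3a,4,5,6-hexahydro-1-benzofuran-4-yl methanesulfonate (C4 and C5 epimers) | C=CC[C@]12C(OS(C)(=O)=O)C(OC)C(=O)C=C1O[C@@H](c1cc(OC)c(OC)c(OC)c1)[C@@H]2C
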